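**Plan**

- Retrosynthesis: the seven O-alkyl groups come off last. Benzo ring B and the furan ring of dihydrobenzofuran 1 are cut together at C3a–C7a, C4–C5 and C6–C7 into an ynol ether, an enyne alkyne and ethoxyacetylene.
- The 1,6-diyne is cut at the O–C(sp) bond, at the alkyne–vinyl bond (Sonogashira) and at C2–C3 (allenylboration of 4-methoxybenzaldehyde). Dihydrobenzofuran 2 is cut at C2–C3 (carbene C–H insertion) back to 5-bromo-2-hydroxy-3-methoxybenzaldehyde.
- Forward: furan ring of dihydrobenzofuran 2 first, then the C3–C2 chain of unit 1 with its two alkynes, then ring B and the second furan ring in one cyclotrimerisation, then dealkylation.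
- Enabling feature: ring B (C3a–C7a) has H at C5 and C7, the styryl group at C4 and oxygen at C6, and shares C3a–C7a with the furan ring. It therefore maps onto three alkynes, two of them held together by the O1–C2–C3 tether.
- Stereochemistry: C3 of unit 2 comes from a chiral dirhodium catalyst and C2 of unit 2 from acid equilibration to trans. A catalyst-set propargylic carbinol is relayed to an allene axis (anti SN2′) and from there to C3 and C2 of unit 1 (chair allenylboration, anti).

Key step: step 16

Remarks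
- Ar2 = (2R,3R)-3-(3,5-dimethoxyphenyl)-7-methoxy-2-(4-methoxyphenyl)-2,3-dihydro-1-benzofuran-5-yl.
- Assumption: Rh2(R-PTAD)4 (step 5) and (S,S)-ProPhenol (step 8) are taken to give the configurations drawn; if a first run shows the opposite sense, the mirror-image catalyst is used and nothing else changes.

Step 1
Reactants: 1 5-bromo-2-hydroxy-3-methoxybenzaldehyde; 2 4-methoxybenzyl chloride
Product: 3 5-bromo-3-methoxy-2-[(4-methoxybenzyl)oxy]benzaldehyde
Conditions: K2CO3, KI (cat.), DMF, 60 °C
Reagents that add atoms: none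
Why: Williamson ether synthesis; the phenoxide of 1 is alkylated by the benzylic chloride, and the aldehyde and aryl bromide are inert to K2CO3.

Step 2
Reactants: 3 5-bromo-3-methoxy-2-[(4-methoxybenzyl)oxy]benzaldehyde; 4 3,5-dimethoxyphenylmagnesium chloride (commercial THF solution)
Product: 5 (±)-{5-bromo-3-methoxy-2-[(4-methoxybenzyl)oxy]phenyl}(3,5-dimethoxyphenyl)methanol
Conditions: THF, 0 °C; aq. NH4Cl
Reagents that add atoms: none
Why: Grignard 1,2-addition to the aldehyde; at 0 °C the aryl bromide does not exchange, and the racemic carbinol centre is removed in the next step.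

Step 3
Reactants: 5 (±)-diaryl carbinol
Product: 6 {5-bromo-3-methoxy-2-[(4-methoxybenzyl)oxy]phenyl}(3,5-dimethoxyphenyl)methanone
Conditions: MnO2 (activated), CH2Cl2, rt
Reagents that add atoms: none
Why: Benzylic alcohol oxidation with MnO2 should give the diaryl ketone without touching the 4-methoxybenzyl ether.

Step 4
Reactants: 6 diaryl ketone
Product: 7 hydrazone of 6 (E/Z mixture)
Conditions: N2H4·H2O (excess), AcOH (cat.), EtOH, 80 °C
Reagents that add atoms: hydrazine (as hydrate), NN
Why: Acid-catalysed condensation of the ketone with hydrazine (hydrazone formation) provides the precursor of the diaryldiazomethane.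

Step 5
Reactants: 7 hydrazone
Product: 9 (2S,3R)-5-bromo-3-(3,5-dimethoxyphenyl)-7-methoxy-2-(4-methoxyphenyl)-2,3-dihydro-1-benzofuran (cis), via diaryldiazomethane 8 (not isolated)
Conditions: MnO2, CH2Cl2, 0 °C; filter; Rh2(R-PTAD)4 (1 mol %), CH2Cl2, 0 °C → rt
Reagents that add atoms: none
Why: MnO2 dehydrogenates the hydrazone to the diazo compound and the chiral dirhodium tetracarboxylate turns it into a donor/donor carbene that inserts into a benzylic C–H bond of the 4-methoxybenzyl ether (intramolecular 1,5 C–H insertion), forming C3–C2 and the furan ring of unit 2; the catalyst sets C3 (R), and the concerted insertion is expected to give the cis (2S) isomer kinetically.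

Step 6
Reactants: 9 cis-(2S,3R) bromide
Product: 10 (2R,3R)-5-bromo-3-(3,5-dimethoxyphenyl)-7-methoxy-2-(4-methoxyphenyl)-2,3-dihydro-1-benzofuran (trans; Ar2–Br)
Conditions: TFA, CH2Cl2, 0 °C → rt
Reagents that add atoms: none
Why: Acid-mediated epimerisation: reversible ionisation of the C2–O bond to the 4-methoxybenzylic cation and re-closure by the phenol oxygen should equilibrate C2 to the more stable 2,3-trans isomer, while C3 is not involved and keeps its configuration.

Step 7
Reactants: 10 Ar2–Br
Product: 12 (2R,3R)-3-(3,5-dimethoxyphenyl)-7-methoxy-2-(4-methoxyphenyl)-2,3-dihydro-1-benzofuran-5-carbaldehyde (Ar2–CHO), via aryllithium 11 (not isolated)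
Conditions: n-BuLi, THF, −78 °C; DMF, −78 → 0 °C; aq. NH4Cl
Reagents that add atoms: N,N-dimethylformamide, CN(C)C=O
Why: Bromine–lithium exchange and formylation of the aryllithium with DMF (Bouveault-type); exchange at −78 °C is faster than any benzylic deprotonation.

Step 8
Reactants: 12 Ar2–CHO; 13 trimethylsilylacetylene
Product: 14 (1R)-1-Ar2-3-(trimethylsilyl)prop-2-yn-1-ol
Conditions: (S,S)-ProPhenol (10 mol %), Me2Zn, Ph3P=O (20 mol %), toluene, 4 °C
Reagents that add atoms: none
Why: Catalytic enantioselective zinc acetylide addition to an aryl aldehyde; the chiral dinuclear zinc catalyst delivers the alkynyl group to one aldehyde face to give the (R) carbinol, the distant centres of unit 2 having no influence.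

Step 9
Reactants: 14 (R)-silylalkynyl carbinol
Product: 15 (1S)-1-Ar2-prop-2-yn-1-ol (same geometry as 14; the descriptor changes only through CIP priority)
Conditions: K2CO3 (cat.), MeOH, rt
Reagents that add atoms: none
Why: Base-mediated methanolysis of the C(sp)–Si bond; nothing else in 14 reacts with K2CO3/MeOH.

Step 10
Reactants: 15 (S)-propargylic alcohol
Product: 16 (1S)-1-Ar2-prop-2-yn-1-yl methyl carbonate
Conditions: ClCO2Me, pyridine, DMAP (cat.), CH2Cl2, 0 °C
Reagents that add atoms: methyl chloroformate, COC(Cl)=O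
Why: O-acylation of the secondary alcohol gives the propargylic carbonate, the leaving group for the SN2′ borylation, with the carbinol configuration unchanged.

Step 11
Reactants: 16 (S)-propargylic carbonate
Product: 17 2-[(Sa)-3-Ar2-propa-1,2-dien-1-yl]-4,4,5,5-tetramethyl-1,3,2-dioxaborolane
Conditions: CuCl (5 mol %), Xantphos (5 mol %), NaO-t-Bu (10 mol %), B2pin2, THF, 0 °C → rt
Reagents that add atoms: bis(pinacolato)diboron, CC1(C)OB(OC1(C)C)B1OC(C)(C)C(C)(C)O1
Why: Copper-catalysed SN2′ borylation of a propargylic carbonate: the Cu–Bpin species adds syn across the terminal alkyne (boron to the terminal carbon) and anti β-elimination of the carbonate converts the (S) carbinol centre into the (Sa) allene axis (centre-to-axis chirality transfer).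

Step 12
Reactants: 17 (Sa)-allenylboronate; 18 4-methoxybenzaldehyde
Product: 19 (1S,2R)-1-(4-methoxyphenyl)-2-Ar2-but-3-yn-1-ol (anti)
Conditions: (PhO)2P(O)OH (10 mol %), 4 Å MS, toluene, 0 °C → rt; aq. NaHCO3
Reagents that add atoms: none
Why: Brønsted-acid-catalysed allenylboration (SE2′ propargylation) through a closed six-membered chair transition state: the new C–C bond forms at the aryl-bearing allene carbon on the face syn to boron, so the (Sa) axis fixes the Ar2-bearing carbon, and the equatorial aryl group of the aldehyde gives the anti carbinol (S).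

Step 13
Reactants: 20 (E)-4-methoxycinnamic acid
Product: 21 (E)-1-(2-bromoethenyl)-4-methoxybenzene
Conditions: NBS, Et3N (5 mol %), CH2Cl2, rt
Reagents that add atoms: N-bromosuccinimide, O=C1CCC(=O)N1Br
Why: Bromodecarboxylation of a cinnamic acid (catalytic Hunsdiecker reaction), which is stereoselective for the (E)-vinyl bromide and favoured by the 4-methoxy group.

Step 14
Reactants: 19 anti-homopropargylic alcohol; 21 (E)-vinyl bromide
Product: 22 (1S,2S,5E)-1,6-bis(4-methoxyphenyl)-2-Ar2-hex-5-en-3-yn-1-ol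
Conditions: Pd(PPh3)4 (3 mol %), CuI (5 mol %), i-Pr2NH, THF, rt
Reagents that add atoms: none
Why: Sonogashira coupling of the terminal alkyne with the vinyl bromide with retention of the E geometry; amine base at room temperature leaves the free alcohol and the propargylic C–H untouched.

Step 15
Reactants: 22 enyne alcohol; 23 trichloroethylene
Product: 26 (1S,2S,5E)-1-(ethynyloxy)-1,6-bis(4-methoxyphenyl)-2-Ar2-hex-5-en-3-yne, via dichlorovinyl ether 24 (not isolated), via lithium alkynyl ether 25 (not isolated)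
Conditions: KH, THF, 0 °C; Cl2C=CHCl, −40 °C → rt; n-BuLi (2.2 equiv), −78 °C; MeOH, −78 °C
Reagents that add atoms: none
Why: Alkoxide/trichloroethylene route to ynol ethers: the potassium alkoxide adds to dichloroacetylene formed in situ to give the (E)-1,2-dichlorovinyl ether, and n-BuLi then effects dehydrochlorination and chlorine–lithium exchange to the lithium alkynyl ether, which MeOH protonates; the carbinol C–O bond is never broken, and the base is limited to 2.2 equiv at −78 °C because the adjacent C–H is propargylic and benzylic.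

Step 16
Reactants: 26 ynol ether/enyne 1,6-diyne; 27 ethoxyacetylene
Product: 28 (2S,3S)-6-ethoxy-2-(4-methoxyphenyl)-4-[(E)-2-(4-methoxyphenyl)ethenyl]-3-Ar2-2,3-dihydro-1-benzofuran
Conditions: Cp*RuCl(cod) (5–10 mol %), 27 (5 equiv), ClCH2CH2Cl, rt, slow addition of 26
Reagents that add atoms: none
Why: Proposed new method: the Cp*RuCl fragment (divalent ruthenium, cod lost) binds the ynol ether and the enyne alkyne of 26 and couples them oxidatively at their inner carbons (C3a–C7a), which closes the furan ring as the five-membered ring fused to a ruthenacycle (formally tetravalent ruthenium) through the O1–C2–C3 tether; ethoxyacetylene then adds across the metal-bound carbons C7 and C4, and reductive elimination closes benzo ring B with the bonds C6–C7 and C4–C5. The closest known reactions are the [2+2+2] cyclotrimerisations of ynamide-tethered 1,6-diynes with monoalkynes to indolines (RhCl(PPh3)3 or ruthenium catalysts), of aryl ynol ether-linked 1,6-diynes to dibenzofurans, and the Cp*RuCl(cod) cotrimerisation of unsymmetrical 1,6-diynes with terminal alkynes; an alkyl ynol ether on an sp3 tether has not been used. No stereocentre is formed, and C2 and C3, set in step 12, are not touched by the neutral catalyst at room temperature. The step needs the ethoxy-bearing carbon to bond to C7 and not to C4: the metallacycle has an unsubstituted terminus (C7–H) and a styryl-bearing one (C4), and this catalyst is known to place the substituent of a terminal alkyne meta to the substituent of the diyne terminus, which is why it is preferred to RhCl(PPh3)3, for which the ortho isomer can dominate. Chemoselectivity rests on the tether (the first C–C bond is intramolecular) and on slow addition of 26 to excess 27, which suppresses diyne dimerisation, while room temperature keeps retro-ene loss of ketene and sigmatropic rearrangement of the benzylic ynol ether slow.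

Step 17
Reactants: 28 6-O-ethyl hexamethyl ether
Product: 29 (2S,3S)-3-[(2R,3R)-3-(3,5-dihydroxyphenyl)-7-hydroxy-2-(4-hydroxyphenyl)-2,3-dihydro-1-benzofuran-5-yl]-2-(4-hydroxyphenyl)-4-[(E)-2-(4-hydroxyphenyl)ethenyl]-2,3-dihydro-1-benzofuran-6-ol (CNP0172909.1)
Conditions: BBr3 (excess), CH2Cl2, −78 → 0 °C; ice-water
Reagents that add atoms: none
Why: Lewis-acid cleavage of the six aryl methyl ethers and the aryl ethyl ether with BBr3, then hydrolysis of the aryl borates; both dihydrobenzofurans are already the thermodynamic trans isomers, so reversible C2–O ionisation cannot change them, and low temperature limits acid-induced reactions of the stilbene.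

**Compound list**

1 | 5-bromo-2-hydroxy-3-methoxybenzaldehyde | COc1cc(Br)cc(C=O)c1O | starting material
2 | 4-methoxybenzyl chloride | COc1ccc(CCl)cc1 | starting material
3 | 5-bromo-3-methoxy-2-[(4-methoxybenzyl)oxy]benzaldehyde | COc1ccc(COc2c(OC)cc(Br)cc2C=O)cc1 | intermediate
4 | 3,5-dimethoxyphenylmagnesium chloride | COc1cc(OC)cc([Mg]Cl)c1 | starting material
5 | (±)-{5-bromo-3-methoxy-2-[(4-methoxybenzyl)oxy]phenyl}(3,5-dimethoxyphenyl)methanol | COc1ccc(COc2c(OC)cc(Br)cc2C(O)c2cc(OC)cc(OC)c2)cc1 | intermediate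
6 | {5-bromo-3-methoxy-2-[(4-methoxybenzyl)oxy]phenyl}(3,5-dimethoxyphenyl)methanone | COc1ccc(COc2c(OC)cc(Br)cc2C(=O)c2cc(OC)cc(OC)c2)cc1 | intermediate
7 | hydrazone of 6 | COc1ccc(COc2c(OC)cc(Br)cc2C(=NN)c2cc(OC)cc(OC)c2)cc1 | intermediate
8 | {5-bromo-3-methoxy-2-[(4-methoxybenzyl)oxy]phenyl}(3,5-dimethoxyphenyl)diazomethane | COc1ccc(COc2c(OC)cc(Br)cc2C(=[N+]=[N-])c2cc(OC)cc(OC)c2)cc1 | intermediate
9 | (2S,3R)-5-bromo-3-(3,5-dimethoxyphenyl)-7-methoxy-2-(4-methoxyphenyl)-2,3-dihydro-1-benzofuran (cis) | Brc1cc(OC)c2c(c1)[C@@H](c1cc(OC)cc(OC)c1)[C@@H](c1ccc(OC)cc1)O2 | intermediate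
10 | (2R,3R)-5-bromo-3-(3,5-dimethoxyphenyl)-7-methoxy-2-(4-methoxyphenyl)-2,3-dihydro-1-benzofuran (trans, Ar2–Br) | Brc1cc(OC)c2c(c1)[C@@H](c1cc(OC)cc(OC)c1)[C@H](c1ccc(OC)cc1)O2 | intermediate
11 | Ar2–Li, the 5-lithio derivative of 10 | [Li]c1cc(OC)c2c(c1)[C@@H](c1cc(OC)cc(OC)c1)[C@H](c1ccc(OC)cc1)O2 | intermediate
12 | (2R,3R)-3-(3,5-dimethoxyphenyl)-7-methoxy-2-(4-methoxyphenyl)-2,3-dihydro-1-benzofuran-5-carbaldehyde | O=Cc1cc(OC)c2c(c1)[C@@H](c1cc(OC)cc(OC)c1)[C@H](c1ccc(OC)cc1)O2 | intermediate
13 | trimethylsilylacetylene | C#C[Si](C)(C)C | starting material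
14 | (1R)-1-Ar2-3-(trimethylsilyl)prop-2-yn-1-ol | C[Si](C)(C)C#C[C@H](O)c1cc(OC)c2c(c1)[C@@H](c1cc(OC)cc(OC)c1)[C@H](c1ccc(OC)cc1)O2 | intermediate
15 | (1S)-1-Ar2-prop-2-yn-1-ol | C#C[C@H](O)c1cc(OC)c2c(c1)[C@@H](c1cc(OC)cc(OC)c1)[C@H](c1ccc(OC)cc1)O2 | intermediate
16 | (1S)-1-Ar2-prop-2-yn-1-yl methyl carbonate | C#C[C@H](OC(=O)OC)c1cc(OC)c2c(c1)[C@@H](c1cc(OC)cc(OC)c1)[C@H](c1ccc(OC)cc1)O2 | intermediate
17 | 2-[(Sa)-3-Ar2-propa-1,2-dien-1-yl]-4,4,5,5-tetramethyl-1,3,2-dioxaborolane | [H]C(B1OC(C)(C)C(C)(C)O1)=[C@]=C([H])c1cc(OC)c2c(c1)[C@@H](c1cc(OC)cc(OC)c1)[C@H](c1ccc(OC)cc1)O2 | intermediate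
18 | 4-methoxybenzaldehyde | COc1ccc(C=O)cc1 | starting material
19 | (1S,2R)-1-(4-methoxyphenyl)-2-Ar2-but-3-yn-1-ol | C#C[C@H](c1cc(OC)c2c(c1)[C@@H](c1cc(OC)cc(OC)c1)[C@H](c1ccc(OC)cc1)O2)[C@@H](c1ccc(OC)cc1)O | intermediate
20 | (E)-4-methoxycinnamic acid | COc1ccc(/C=C/C(=O)O)cc1 | starting material
21 | (E)-1-(2-bromoethenyl)-4-methoxybenzene | COc1ccc(/C=C/Br)cc1 | intermediate
22 | (1S,2S,5E)-1,6-bis(4-methoxyphenyl)-2-Ar2-hex-5-en-3-yn-1-ol | COc1ccc(/C=C/C#C[C@H](c2cc(OC)c3c(c2)[C@@H](c2cc(OC)cc(OC)c2)[C@H](c2ccc(OC)cc2)O3)[C@@H](c2ccc(OC)cc2)O)cc1 | intermediate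
23 | trichloroethylene | ClC=C(Cl)Cl | starting material
24 | (E)-1,2-dichloroethenyl ether of 22 | COc1ccc(/C=C/C#C[C@H](c2cc(OC)c3c(c2)[C@@H](c2cc(OC)cc(OC)c2)[C@H](c2ccc(OC)cc2)O3)[C@@H](c2ccc(OC)cc2)O/C(Cl)=C\Cl)cc1 | intermediate
25 | lithium acetylide of ynol ether 26 | COc1ccc(/C=C/C#C[C@H](c2cc(OC)c3c(c2)[C@@H](c2cc(OC)cc(OC)c2)[C@H](c2ccc(OC)cc2)O3)[C@@H](c2ccc(OC)cc2)OC#C[Li])cc1 | intermediate
26 | (1S,2S,5E)-1-(ethynyloxy)-1,6-bis(4-methoxyphenyl)-2-Ar2-hex-5-en-3-yne | COc1ccc(/C=C/C#C[C@H](c2cc(OC)c3c(c2)[C@@H](c2cc(OC)cc(OC)c2)[C@H](c2ccc(OC)cc2)O3)[C@@H](c2ccc(OC)cc2)OC#C)cc1 | intermediate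
27 | ethoxyacetylene | CCOC#C | starting material
28 | (2S,3S)-6-ethoxy-2-(4-methoxyphenyl)-4-[(E)-2-(4-methoxyphenyl)ethenyl]-3-Ar2-2,3-dihydro-1-benzofuran | COc1ccc(/C=C/c2cc(OCC)cc3c2[C@H](c2cc(OC)c4c(c2)[C@@H](c2cc(OC)cc(OC)c2)[C@H](c2ccc(OC)cc2)O4)[C@@H](c2ccc(OC)cc2)O3)cc1 | intermediate
29 | CNP0172909.1, the heptaphenol named in step 17 | Oc1ccc(/C=C/c2cc(O)cc3c2[C@H](c2cc(O)c4c(c2)[C@@H](c2cc(O)cc(O)c2)[C@H](c2ccc(O)cc2)O4)[C@@H](c2ccc(O)cc2)O3)cc1 | target

**Step count and risks**

Total: 17 steps. Longest linear sequence: 16 steps (steps 1–12 and 14–17, from 1); step 13 is a one-step side branch.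

Most likely to fail:

1. Step 16. The ynol ether may be lost by ketene extrusion (retro-ene) or sigmatropic shift before the metal engages it, ethoxyacetylene may insert in the opposite orientation, or the partners may homo-trimerise. Fallback with known reactions, which also bypasses step 15: it sets out from enyne alcohol 22. Silylation with chloro(ethynyl)dimethylsilane (imidazole, CH2Cl2) gives the alkynylsilyl ether F1, a diyne with a temporary silicon tether. Cyclotrimerisation of F1 with 27 under Cp*RuCl(cod) forms ring B as the benzoxasiline F2, with silicon on the future C7a. Tamao–Fleming oxidation (KF, KHCO3, H2O2, THF/MeOH) cleaves the aryl–silicon bond to the phenol alcohol F3. Acid-catalysed cyclodehydration of F3 (p-TsOH cat., CH2Cl2, 0 °C) through the 4-methoxybenzylic cation closes the furan ring as the trans isomer and returns to the route at 28.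

2. Step 11. Copper acetylide formation at the terminal alkyne could open an ionising pathway that erodes the configuration, and the aryl-substituted allenylboronate could isomerise or lose boron on isolation. Fallback: it sets out from carbonate 16 and goes directly to 19, skipping 17. Zerovalent palladium (from Pd(OAc)2/PPh3) with Et2Zn in THF at −20 °C, in the presence of aldehyde 18, converts 16 by anti SN2′ oxidative addition and transmetalation into the allenyl(ethyl)zinc reagent F4. F4 is not isolated and adds to 18 through a cyclic transition state to give the anti alcohol 19, where the route continues.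

3. Step 17. Under BBr3 and the HBr it releases, the stilbene may cyclise onto the electron-rich rings or the dihydrobenzofurans may open irreversibly. Fallback: it sets out from 28 and uses nucleophilic instead of Lewis-acid dealkylation. Excess NaSEt in DMF at 150 °C removes the methyl and ethyl groups by SN2 attack, leaving the heptaphenoxide, and acidification on work-up gives 29.

**Further compounds**

F1 | step 16 | ethynyl(dimethyl)silyl ether of 22 | COc1ccc(/C=C/C#C[C@H](c2cc(OC)c3c(c2)[C@@H](c2cc(OC)cc(OC)c2)[C@H](c2ccc(OC)cc2)O3)[C@@H](c2ccc(OC)cc2)O[Si](C)(C)C#C)cc1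
F2 | step 16 | (3S,4S)-7-ethoxy-1,1-dimethyl-3-(4-methoxyphenyl)-5-[(E)-2-(4-methoxyphenyl)ethenyl]-4-Ar2-3,4-dihydro-1H-2,1-benzoxasiline | COc1ccc(/C=C/c2cc(OCC)cc3c2[C@H](c2cc(OC)c4c(c2)[C@@H](c2cc(OC)cc(OC)c2)[C@H](c2ccc(OC)cc2)O4)[C@@H](c2ccc(OC)cc2)O[Si]3(C)C)cc1
F3 | step 16 | 5-ethoxy-2-[(1S,2S)-2-hydroxy-2-(4-methoxyphenyl)-1-Ar2-ethyl]-3-[(E)-2-(4-methoxyphenyl)ethenyl]phenol | COc1ccc(/C=C/c2cc(OCC)cc(O)c2[C@H](c2cc(OC)c3c(c2)[C@@H](c2cc(OC)cc(OC)c2)[C@H](c2ccc(OC)cc2)O3)[C@@H](c2ccc(OC)cc2)O)cc1
F4 | step 11 | ethyl[(Sa)-3-Ar2-propa-1,2-dien-1-yl]zinc | [H]C([Zn]CC)=[C@]=C([H])c1cc(OC)c2c(c1)[C@@H](c1cc(OC)cc(OC)c1)[C@H](c1ccc(OC)cc1)O2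
F0 | step 17 | none | none
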